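We have two questions, in order: how many living ends does each flask carry, and how long do they work on the free monomer that the other steps leave?

    free monomer + initiator → living end + monomer in chains (k1 = 0.00104 M⁻¹ s⁻¹)
    free monomer + living end → monomer in chains + living end, rate k2*[living end]*[free monomer] (k2 = 6.23 × 10⁻⁴ M⁻¹ s⁻¹)
    living end + transfer agent → dead chain (k3 = 1.21 × 10⁻⁴ M⁻¹ s⁻¹)
    free monomer ⇌ dormant form (K4 = 1.9, k4 = 1.97 × 10⁻⁵ s⁻¹)
    free monomer + monomer in chains → side product (k5 = 5.73 × 10⁻⁶ M⁻¹ s⁻¹)
    protic impurity + free monomer → quenched substrate (k6 = 1.58 × 10⁻⁴ M⁻¹ s⁻¹)

| flask | free monomer | transfer agent | protic impurity | initiator | time |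
|---|---|---|---|---|---|
| epsilon | 1.5 M | 0.0450 M | 0.450 M | 15 mM | 8.0 h |
| theta | 1.5 M | 0.0450 M | 0.450 M | 45 mM | 8.0 h |

- a species is counted by the free monomer in it: one side product counts as two
- run time (epsilon): 8.0 h

* which of these there is most of at the end, counted by the free monomer in it, epsilon (side product / free monomer / monomer in chains)
* which of these there is most of at the end, counted by the free monomer in it, theta (side product / free monomer / monomer in chains)
* amount of the one of these that there is most of at the end, in percent of the free monomer charged, epsilon
* amount of the one of these that there is most of at the end, in percent of the free monomer charged, theta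

First, the balance of the initiator: c(initiator) + c(living end) + c(dead chain) stays at its charge, cN. At the start the initiator has a half-life of 0.123 h, shorter than the run. A living end has about 35.4 h against the transfer agent, longer than the run. So we set c(living end) equal to cN, and propagation is then pseudo-first-order in free monomer.

This gives our measure, the chain exposure x = k2·cN·t. It is 0.269 for epsilon and 0.807 for theta.

Second, what competes for the free monomer? The protic impurity has a half-life of 0.812 h at the starting c(free monomer), shorter than the run. So we take its charge off first, which leaves a pool of 70.0 % of the free monomer charged. The dormant form then pulls with 0.567 over the run, and we count its forward step alone.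

We let the pool fall as exp(−x−y) and give chains the share x/(x+y). On this reckoning epsilon keeps 30.3 % free monomer against 12.8 % in chains, so free monomer leads. Reckoned alike, theta keeps 17.7 % against 30.7 %, so chains lead.

The forecast names free monomer at 31.5 % for epsilon and monomer in chains at 30.5 % for theta, since the larger initiator charge “roughly triples chain growth”. Its amount for epsilon stands above ours, and its amount for theta below ours.

The flasks give free monomer at 31.7 % in epsilon and monomer in chains at 31.1 % in theta, so the forecast held. At the end of theta, initiator stands at 0 %, and living end 0.0390 M and dead chain 0.00597 M add up to 0.0450 M, the initiator charge. From epsilon to theta the exposure grew by a factor of 3.00, and monomer in chains by 2.45, which is less.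

The neighbour is epsilon with 0.037 M of initiator. Its exposure is 0.664, and our reckoning then gives free monomer 20.4 % and monomer in chains 26.7 %. The neighbour flask gave free monomer 20.8 % and monomer in chains 26.9 %.

(The constants used here were drawn at random within sensible limits, and the outcome is calculated.)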